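The route rests on cutting two bonds of the seven-membered ring (azulene numbering): C8–C8a, between the free carbinol and the methyl-bearing fusion carbon, and C3a–C4, between the fusion CH and the ester carbon. With C3 as a ketone, C3–C3a–C8a is the carbonyl/α/β array of a cyclopentenone and C8 is an allylic carbinol beside it. One operation, an anionic oxy-Cope shift followed by aldol capture of the enolate it releases, should therefore forge both bonds and four stereocentres. Its precursor is a tertiary 1-allylcyclopent-2-enol carrying an E enol ether, plus 3-methylbut-3-enal; ring-closing metathesis then closes the seven-membered ring.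

Key step: step 4

Remark: atoms are numbered as in azulene (C3 bears isopropyl and hydroxyl, C3a and C8a are the fusion carbons, C4 bears the ester, C8 the free hydroxyl); alkyne 2 is assumed to be a catalogue compound (otherwise one etherification from propargyl alcohol).

Step 1
Reactants: 1 3-methylcyclopent-2-en-1-one; 2 1-methoxy-4-[(prop-2-yn-1-yloxy)methyl]benzene
Product: 5 (1R)-1-[(1E)-3-(4-methoxybenzyloxy)prop-1-en-1-yl]-3-methylcyclopent-2-en-1-ol, via alkenylzirconocene chloride 3 (not isolated), via alkenyl(methyl)zinc 4 (not isolated)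
Conditions: 2, Cp2Zr(H)Cl, CH2Cl2, rt; Me2Zn, toluene, −78 °C; then 1, Ti(OiPr)4 (1.2 eq), bis(camphorsulfonamide) diol ligand of trans-cyclohexane-1,2-diamine (10 mol %, antipode chosen for the R carbinol), rt; H2O
Reagents that add atoms: none
Why: Titanium-promoted catalytic asymmetric 1,2-addition of an alkenylzinc reagent to a ketone (hydrozirconation, then Zr-to-Zn exchange, keeps the E alkene) should attack only the carbonyl of the enone and set the tertiary carbinol as R under control of the chiral ligand.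

Step 2
Reactants: 5 (1R)-1-[(1E)-3-(4-methoxybenzyloxy)prop-1-en-1-yl]-3-methylcyclopent-2-en-1-ol
Product: 6 (1R)-1-[(2E)-3-(4-methoxybenzyloxy)prop-2-en-1-yl]-3-methylcyclopent-2-en-1-ol
Conditions: [Ir(cod)(PMePh2)2]PF6 (2 mol %, pre-activated with H2), THF, rt; Et3N quench
Reagents that add atoms: none
Why: Iridium-hydride isomerisation of an allyl ether to its prop-1-enyl ether should move the double bond toward oxygen only (the carbinol carbon carries no hydrogen) and give the E enol ether through a syn π-allyl hydride, leaving the stereocentre untouched.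

Step 3
Reactants: 7 3-methylbut-3-en-1-ol
Product: 8 3-methylbut-3-enal
Conditions: Dess–Martin periodinane, NaHCO3, CH2Cl2, 0 °C to rt; used at once as a cold solution
Reagents that add atoms: none
Why: Dess–Martin oxidation under bicarbonate buffer should give the β,γ-unsaturated aldehyde without shifting the alkene into conjugation.

Step 4
Reactants: 6 (1R)-1-[(2E)-3-(4-methoxybenzyloxy)prop-2-en-1-yl]-3-methylcyclopent-2-en-1-ol; 8 3-methylbut-3-enal
Product: 12 (2S,3S)-2-[(1S)-1-hydroxy-3-methylbut-3-en-1-yl]-3-[(1R)-1-(4-methoxybenzyloxy)prop-2-en-1-yl]-3-methylcyclopentan-1-one, via potassium alkoxide 9 (not isolated), via potassium enolate 10 (not isolated), via chlorozinc enolate 11 (not isolated)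
Conditions: KH (1.1 eq), 18-crown-6, THF, 0 to 40 °C; cool to −78 °C, ZnCl2; then 8, −78 °C; H2O quench
Reagents that add atoms: none
Why: KH/18-crown-6 converts 6 into the free alkoxide 9, whose anionic oxy-Cope ([3,3]) shift joins the enol-ether terminus to the methyl-bearing ring carbon and releases the regiodefined enolate 10; after exchange to zinc (11) this adds to aldehyde 8 in a Zimmerman–Traxler aldol. The closest known reaction types are the anionic oxy-Cope rearrangement of 1-allylcycloalk-2-enols used as a conjugate-allylation equivalent, and the three-component conjugate addition/enolate aldol coupling. No ring is closed here: the step attaches, on the existing five-membered ring, the two side chains that step 5 joins. The quaternary centre should be set by suprafacial transfer of the allyl unit across the ring face fixed by the carbinol of 6 (chair-like transition state bridging C1 and C3 of the cyclopentene), and the ether carbinol by the E enol ether, which places the 4-methoxybenzyloxy group equatorial. The two aldol centres should follow from attack of the aldehyde on the enolate face away from the branched alkoxyallyl group (cis to methyl) and from the fixed E geometry of the cyclic enolate (anti aldol). The step needs the [3,3] shift to beat cleavage of 9 into enone 1 and chair to beat boat; the crown-separated potassium alkoxide, the compact cyclic diene and the unhindered enol-ether CH should favour both.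

Step 5
Reactants: 12 (2S,3S)-2-[(1S)-1-hydroxy-3-methylbut-3-en-1-yl]-3-[(1R)-1-(4-methoxybenzyloxy)prop-2-en-1-yl]-3-methylcyclopentan-1-one
Product: 13 (3aS,4S,8R,8aS)-4-hydroxy-8-(4-methoxybenzyloxy)-6,8a-dimethyl-2,3a,4,5,8,8a-hexahydroazulen-3(1H)-one
Conditions: second-generation Grubbs catalyst RuCl2(=CHPh)(H2IMes)(PCy3) (5 mol %), toluene, 80 °C, argon sweep
Reagents that add atoms: none
Why: Ring-closing metathesis between the vinyl group and the 1,1-disubstituted alkene of the two trans side chains should close the seven-membered ring as its Z trisubstituted alkene, with loss of ethene and no stereocentre touched.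

Step 6
Reactants: 13 (3aS,4S,8R,8aS)-4-hydroxy-8-(4-methoxybenzyloxy)-6,8a-dimethyl-2,3a,4,5,8,8a-hexahydroazulen-3(1H)-one
Product: 14 (3R,3aS,4S,8R,8aS)-8-(4-methoxybenzyloxy)-6,8a-dimethyl-3-(propan-2-yl)-1,2,3,3a,4,5,8,8a-octahydroazulene-3,4-diol
Conditions: iPrMgCl (3 eq), anhydrous CeCl3, THF, −78 to 0 °C; H2O
Reagents that add atoms: isopropylmagnesium chloride, CC(C)[Mg]Cl
Why: Organocerium 1,2-addition suppresses enolisation and retro-aldol of the β-hydroxy ketone, and the isopropyl group should enter from the face of the C3a hydrogen, opposite the angular methyl, which places the new tertiary hydroxyl cis to that methyl (3R).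

Step 7
Reactants: 14 (3R,3aS,4S,8R,8aS)-8-(4-methoxybenzyloxy)-6,8a-dimethyl-3-(propan-2-yl)-1,2,3,3a,4,5,8,8a-octahydroazulene-3,4-diol; 15 4-methoxybenzoyl chloride
Product: 16 (3R,3aS,4S,8R,8aS)-3-hydroxy-8-(4-methoxybenzyloxy)-6,8a-dimethyl-3-(propan-2-yl)-1,2,3,3a,4,5,8,8a-octahydroazulen-4-yl 4-methoxybenzoate
Conditions: Et3N, DMAP (cat.), CH2Cl2, 0 °C to rt
Reagents that add atoms: none
Why: DMAP-catalysed acylation with the acid chloride should esterify only the secondary C4 hydroxyl, the tertiary C3 hydroxyl being inert and C8 still protected.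

Step 8
Reactants: 16 (3R,3aS,4S,8R,8aS)-3-hydroxy-8-(4-methoxybenzyloxy)-6,8a-dimethyl-3-(propan-2-yl)-1,2,3,3a,4,5,8,8a-octahydroazulen-4-yl 4-methoxybenzoate
Product: 17 (3R,3aS,4S,8R,8aS)-3,8-dihydroxy-6,8a-dimethyl-3-(propan-2-yl)-1,2,3,3a,4,5,8,8a-octahydroazulen-4-yl 4-methoxybenzoate
Conditions: DDQ, CH2Cl2/pH 7 buffer, 0 °C
Reagents that add atoms: none
Why: Oxidative cleavage of the 4-methoxybenzyl ether by DDQ (hydride abstraction, then hydrolysis of the oxocarbenium ion) should free the C8 hydroxyl without harming the electron-poorer anisoate, the alkene or the tertiary alcohol.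

Compound list
1 | 3-methylcyclopent-2-en-1-one | CC1=CC(=O)CC1 | starting material
2 | 1-methoxy-4-[(prop-2-yn-1-yloxy)methyl]benzene | C#CCOCc1ccc(OC)cc1 | starting material
3 | chlorobis(cyclopentadienyl)[(1E)-3-(4-methoxybenzyloxy)prop-1-en-1-yl]zirconium (cyclopentadienyl rings drawn σ-bonded) | COc1ccc(COC/C=C/[Zr](Cl)(C2C=CC=C2)C2C=CC=C2)cc1 | intermediate
4 | [(1E)-3-(4-methoxybenzyloxy)prop-1-en-1-yl](methyl)zinc | COc1ccc(COC/C=C/[Zn]C)cc1 | intermediate
5 | (1R)-1-[(1E)-3-(4-methoxybenzyloxy)prop-1-en-1-yl]-3-methylcyclopent-2-en-1-ol | CC1=C[C@](O)(/C=C/COCc2ccc(OC)cc2)CC1 | intermediate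
6 | (1R)-1-[(2E)-3-(4-methoxybenzyloxy)prop-2-en-1-yl]-3-methylcyclopent-2-en-1-ol | CC1=C[C@](O)(C/C=C/OCc2ccc(OC)cc2)CC1 | intermediate
7 | 3-methylbut-3-en-1-ol | CC(=C)CCO | starting material
8 | 3-methylbut-3-enal | CC(=C)CC=O | intermediate
9 | potassium (1R)-1-[(2E)-3-(4-methoxybenzyloxy)prop-2-en-1-yl]-3-methylcyclopent-2-en-1-olate | CC1=C[C@]([O-])(C/C=C/OCc2ccc(OC)cc2)CC1.[K+] | intermediate
10 | potassium (3S)-3-[(1R)-1-(4-methoxybenzyloxy)prop-2-en-1-yl]-3-methylcyclopent-1-en-1-olate | [K+].[O-]C1=C[C@@](C)([C@H](OCc2ccc(OC)cc2)C=C)CC1 | intermediate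
11 | chlorozinc (3S)-3-[(1R)-1-(4-methoxybenzyloxy)prop-2-en-1-yl]-3-methylcyclopent-1-en-1-olate | Cl[Zn]OC1=C[C@@](C)([C@H](OCc2ccc(OC)cc2)C=C)CC1 | intermediate
12 | (2S,3S)-2-[(1S)-1-hydroxy-3-methylbut-3-en-1-yl]-3-[(1R)-1-(4-methoxybenzyloxy)prop-2-en-1-yl]-3-methylcyclopentan-1-one | O[C@@H](CC(C)=C)[C@H]1C(=O)CC[C@]1(C)[C@H](OCc2ccc(OC)cc2)C=C | intermediate
13 | (3aS,4S,8R,8aS)-4-hydroxy-8-(4-methoxybenzyloxy)-6,8a-dimethyl-2,3a,4,5,8,8a-hexahydroazulen-3(1H)-one | O[C@H]1CC(C)=C[C@@H](OCc2ccc(OC)cc2)[C@@]3(C)CCC(=O)[C@H]13 | intermediate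
14 | (3R,3aS,4S,8R,8aS)-8-(4-methoxybenzyloxy)-6,8a-dimethyl-3-(propan-2-yl)-1,2,3,3a,4,5,8,8a-octahydroazulene-3,4-diol | O[C@H]1CC(C)=C[C@@H](OCc2ccc(OC)cc2)[C@@]3(C)CC[C@@](O)(C(C)C)[C@H]13 | intermediate
15 | 4-methoxybenzoyl chloride | COc1ccc(cc1)C(Cl)=O | starting material
16 | (3R,3aS,4S,8R,8aS)-3-hydroxy-8-(4-methoxybenzyloxy)-6,8a-dimethyl-3-(propan-2-yl)-1,2,3,3a,4,5,8,8a-octahydroazulen-4-yl 4-methoxybenzoate | COc1ccc(C(=O)O[C@H]2CC(C)=C[C@@H](OCc4ccc(OC)cc4)[C@@]3(C)CC[C@@](O)(C(C)C)[C@H]23)cc1 | intermediate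
17 | (3R,3aS,4S,8R,8aS)-3,8-dihydroxy-6,8a-dimethyl-3-(propan-2-yl)-1,2,3,3a,4,5,8,8a-octahydroazulen-4-yl 4-methoxybenzoate | COc1ccc(C(=O)O[C@H]2CC(C)=C[C@@H](O)[C@@]3(C)CC[C@@](O)(C(C)C)[C@H]23)cc1 | target

Total step count: 8
Longest linear sequence: 7 steps (steps 1, 2, 4, 5, 6, 7, 8)

Steps most likely to fail

Step 4. The tertiary bis-allylic alkoxide may cleave into enone 1 and an oxyallyl anion faster than it rearranges, which would lose the stereochemical relay. Some material may pass through the boat transition state and erode the configuration at the ether carbinol. The basic enolate may also be quenched by proton transfer from the readily enolised aldehyde. The fallback sets out from 6 and removes every basic intermediate. Silylation (TMSCl, imidazole) should give {(1R)-1-[(2E)-3-(4-methoxybenzyloxy)prop-2-en-1-yl]-3-methylcyclopent-2-en-1-yl}oxy(trimethyl)silane F1. Thermal siloxy-Cope rearrangement (about 220 °C, o-dichlorobenzene, base-washed sealed tube) should deliver the regiodefined silyl enol ether {[(3S)-3-[(1R)-1-(4-methoxybenzyloxy)prop-2-en-1-yl]-3-methylcyclopent-1-en-1-yl]oxy}(trimethyl)silane F2. A Mukaiyama aldol of F2 with 8 (BF3·OEt2, CH2Cl2, −78 °C) comes back to the route at 12; the aldol diastereomers would then have to be separated.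

Step 2. The cationic iridium hydride may ionise the tertiary bis-allylic alcohol, or add the γ-hydroxyl across the newly formed enol ether to give a spiro-acetal; incomplete E selectivity is a further hazard. The fallback sets out from 1 and builds the E enol ether by C–O coupling instead. Enantioselective Sakurai–Hosomi allylation of the ketone (allyltrimethoxysilane, AgF, DIFLUORPHOS antipode chosen for the R carbinol, MeOH, THF, −78 °C) should give (1R)-1-allyl-3-methylcyclopent-2-en-1-ol F3. Cross-metathesis with 4,4,5,5-tetramethyl-2-vinyl-1,3,2-dioxaborolane (second-generation Grubbs catalyst) should give (1R)-3-methyl-1-[(2E)-3-(4,4,5,5-tetramethyl-1,3,2-dioxaborolan-2-yl)prop-2-en-1-yl]cyclopent-2-en-1-ol F4. Coupling of F4 with 4-methoxybenzyl alcohol promoted by Cu(OAc)2 (Et3N, 4 Å sieves, air), with retention of alkene geometry, comes back to the route at 6.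

Step 1. Facial discrimination of a ketone whose two α-carbons differ only as CH= and CH2 may be poor, giving low enantiomeric purity that every later step would carry. The fallback sets out from 1 and takes the chirality from a secondary alcohol. CBS reduction ((R)-2-methyl-CBS-oxazaborolidine, BH3·SMe2) should give (1S)-3-methylcyclopent-2-en-1-ol F5, and carbamoylation (N,N-diisopropylcarbamoyl chloride, NaH) the ester (1S)-3-methylcyclopent-2-en-1-yl N,N-di(propan-2-yl)carbamate F6. Lithiation (sBuLi, TMEDA, Et2O, −78 °C) and borylation would use 2-[(1E)-3-(4-methoxybenzyloxy)prop-1-en-1-yl]-4,4,5,5-tetramethyl-1,3,2-dioxaborolane F7, made from 2 with pinacolborane and catalytic Cp2Zr(H)Cl. The 1,2-metallate shift should then give 2-{(1S)-1-[(1E)-3-(4-methoxybenzyloxy)prop-1-en-1-yl]-3-methylcyclopent-2-en-1-yl}-4,4,5,5-tetramethyl-1,3,2-dioxaborolane F8. Oxidation (H2O2, NaOH), with the new carbon group standing where the carbinol hydrogen stood, comes back to the route at 5.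

Further compounds
F1 | step 4 | {(1R)-1-[(2E)-3-(4-methoxybenzyloxy)prop-2-en-1-yl]-3-methylcyclopent-2-en-1-yl}oxy(trimethyl)silane | CC1=C[C@](O[Si](C)(C)C)(C/C=C/OCc2ccc(OC)cc2)CC1
F2 | step 4 | {[(3S)-3-[(1R)-1-(4-methoxybenzyloxy)prop-2-en-1-yl]-3-methylcyclopent-1-en-1-yl]oxy}(trimethyl)silane | C[Si](C)(C)OC1=C[C@@](C)([C@H](OCc2ccc(OC)cc2)C=C)CC1
F3 | step 2 | (1R)-1-allyl-3-methylcyclopent-2-en-1-ol | CC1=C[C@](O)(CC=C)CC1
F4 | step 2 | (1R)-3-methyl-1-[(2E)-3-(4,4,5,5-tetramethyl-1,3,2-dioxaborolan-2-yl)prop-2-en-1-yl]cyclopent-2-en-1-ol | CC1=C[C@](O)(C/C=C/B2OC(C)(C)C(C)(C)O2)CC1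
F5 | step 1 | (1S)-3-methylcyclopent-2-en-1-ol | CC1=C[C@@H](O)CC1
F6 | step 1 | (1S)-3-methylcyclopent-2-en-1-yl N,N-di(propan-2-yl)carbamate | CC1=C[C@@H](OC(=O)N(C(C)C)C(C)C)CC1
F7 | step 1 | 2-[(1E)-3-(4-methoxybenzyloxy)prop-1-en-1-yl]-4,4,5,5-tetramethyl-1,3,2-dioxaborolane | COc1ccc(COC/C=C/B2OC(C)(C)C(C)(C)O2)cc1
F8 | step 1 | 2-{(1S)-1-[(1E)-3-(4-methoxybenzyloxy)prop-1-en-1-yl]-3-methylcyclopent-2-en-1-yl}-4,4,5,5-tetramethyl-1,3,2-dioxaborolane | CC1=C[C@](B2OC(C)(C)C(C)(C)O2)(/C=C/COCc3ccc(OC)cc3)CC1
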